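The plan cuts both pyranone rings of the 6,8'-bicoumarin at C2–C3 and C2'–C3'. In each ring C2 is bonded to O1, to its carbonyl oxygen and to C3, so it is a carbonic acid carbon. It can be attached first to the phenol oxygen (future O1) as a diethylcarbamate and then handed over to the methyl carbon of the ortho acetyl group (future C3, next to C4). One base treatment of the biaryl bis(2-acetylaryl diethylcarbamate) forms both C–C bonds and frees both phenols for lactonisation. This precursor comes from a Negishi-built tetra-ortho-substituted biaryl of two 3,5-dimethoxytoluene units, acetylated twice and demethylated next to each ketone.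

Key step: step 6

Assumption: the target SMILES leaves the configuration of the C6–C8' axis open, so the route aims at the racemate. The axis becomes stereogenic in step 3, when ring B loses its symmetry.

Labels: ring A (unprimed biphenyl locants, C1 = axis, C2 = CH3) becomes the C6-linked coumarin. Ring B (primed locants, C1' = axis, C4' = CH3) becomes the C8'-linked coumarin.

Step 1
Reactants: 1 3,5-dimethoxytoluene
Product: 2 2-bromo-3,5-dimethoxytoluene
Conditions: NBS (1.0 equiv), MeCN, 0 °C to rt, dark
Reagents that add atoms: N-bromosuccinimide, O=C1CCC(=O)N1Br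
Why: Electrophilic aromatic bromination with NBS in a polar solvent should go to C2, para to one methoxy group and ortho to the other, because C4 between both methoxy groups is more crowded, and one equivalent without light or initiator avoids dibromination and benzylic bromination.

Step 2
Reactants: 1 3,5-dimethoxytoluene; 2 2-bromo-3,5-dimethoxytoluene
Product: 5 2',4,6,6'-tetramethoxy-2,4'-dimethylbiphenyl, via aryllithium 3 (not isolated), via arylzinc chloride 4 (not isolated)
Conditions: 1, n-BuLi, THF, 0 °C to rt; ZnCl2, THF, 0 °C to rt; then 2, Pd2(dba)3 (cat.), RuPhos (cat.), THF, 70 °C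
Reagents that add atoms: n-butyllithium, CCCC[Li] (Li of 3 only); zinc chloride, Cl[Zn]Cl (Zn and Cl of 4 only); nothing from them remains in 5
Why: Directed ortho-metalation puts lithium at C4 between the two methoxy groups, transmetalation to zinc gives a nucleophile free of the protodeboronation problem of 2,6-dialkoxyarylboronic acids, and Negishi coupling on zerovalent palladium with the bulky electron-rich biarylphosphine RuPhos is an established entry to tetra-ortho-substituted biaryls.

Step 3
Reactants: 5 2',4,6,6'-tetramethoxy-2,4'-dimethylbiphenyl; 6 acetyl chloride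
Product: 7 3,5'-diacetyl-2',4,6,6'-tetramethoxy-2,4'-dimethylbiphenyl (racemic)
Conditions: AcCl (2.5 equiv), TiCl4 (2.5 equiv), CH2Cl2, −10 °C to rt; ice-water work-up
Reagents that add atoms: acetyl chloride, CC(Cl)=O
Why: In this twofold Friedel–Crafts acylation, ring A should react at C3 (para to the C6 methoxy group, between CH3 and OCH3) rather than at C5 between two methoxy groups, as 3,5-dimethoxytoluene itself does, while C3' and C5' of ring B are equivalent and each ring is deactivated after its first acylation.

Step 4
Reactants: 7 3,5'-diacetyl-2',4,6,6'-tetramethoxy-2,4'-dimethylbiphenyl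
Product: 8 3,5'-diacetyl-4,6'-dihydroxy-2',6-dimethoxy-2,4'-dimethylbiphenyl
Conditions: BCl3 (3 equiv), CH2Cl2, −78 °C to 0 °C; H2O
Reagents that add atoms: none
Why: In this chelation-controlled aryl methyl ether cleavage, BCl3 binds each ketone oxygen and removes only the single methoxy group ortho to it (C4 and C6') through a six-membered boron chelate, so the C6 and C2' methoxy groups (future C7 and C7' OCH3) should survive.

Step 5
Reactants: 8 3,5'-diacetyl-4,6'-dihydroxy-2',6-dimethoxy-2,4'-dimethylbiphenyl; 9 diethylcarbamoyl chloride
Product: 10 3,5'-diacetyl-2',6-dimethoxy-2,4'-dimethylbiphenyl-4,6'-diyl bis(diethylcarbamate)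
Conditions: ClC(O)NEt2 (3 equiv), K2CO3, DMAP (cat.), MeCN, reflux
Reagents that add atoms: diethylcarbamoyl chloride, CCN(CC)C(Cl)=O
Why: O-Carbamoylation of the phenoxides (nucleophilic acyl substitution) with excess reagent and heat should overcome hydrogen bonding and crowding, while the carbonate base is too weak to start migration of the unreactive carbamates onto the ketone carbons.

Step 6
Reactants: 10 3,5'-diacetyl-2',6-dimethoxy-2,4'-dimethylbiphenyl-4,6'-diyl bis(diethylcarbamate)
Product: 11 3,3'-(4,6'-dihydroxy-2',6-dimethoxy-2,4'-dimethylbiphenyl-3,5'-diyl)bis(N,N-diethyl-3-oxopropanamide)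
Conditions: NaH (6 equiv), THF, reflux; then 1 M HCl, 0 °C
Reagents that add atoms: none
Why: NaH turns each acetyl group into its sodium enolate, whose terminal carbon (future C3 or C3') adds to the carbamate carbonyl (future C2 or C2') on the neighbouring ring oxygen via a six-membered cyclic transition state made of C3, C4, C4a, C8a, O1 and C2, and the tetrahedral adduct collapses with departure of the aryloxide, so that the CONEt2 unit moves from O to C. The reaction type is the carbamoyl Baker–Venkataraman rearrangement, established for simple 2-acetylaryl diethylcarbamates and run here twice in one molecule. A second equivalent of base per ring deprotonates the acidic methylene of each new β-keto amide, which makes both transfers irreversible and explains the need for at least four equivalents of NaH. No ring is closed, no stereocentre is created, and the stereogenic axis is not touched. The selectivity needed is transfer within each ring instead of aldol condensation, intermolecular acylation or transfer across the axis; the ortho placement of enolate and carbamate gives a high effective molarity, the diethylcarbamate is a weak electrophile toward outside nucleophiles, and the carbamate of the other ring could only be reached through a transition state of nine or more members. The aryl methyl groups ortho to the ketones are much less acidic than the acetyl CH3 groups, so enolisation should take place at the right carbon.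

Step 7
Reactants: 11 3,3'-(4,6'-dihydroxy-2',6-dimethoxy-2,4'-dimethylbiphenyl-3,5'-diyl)bis(N,N-diethyl-3-oxopropanamide)
Product: 12 4,4'-dihydroxy-7,7'-dimethoxy-5,5'-dimethyl-6,8'-bichromene-2,2'-dione
Conditions: CF3CO2H, toluene, reflux
Reagents that add atoms: none
Why: In this acid-promoted lactonisation (6-exo-trig addition–elimination), each ortho phenol adds to its protonated amide carbonyl and diethylamine leaves as its salt, which is the standard closure of carbamoyl Baker–Venkataraman products to 4-hydroxycoumarins.

Step 8
Reactants: 12 4,4'-dihydroxy-7,7'-dimethoxy-5,5'-dimethyl-6,8'-bichromene-2,2'-dione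
Product: 13 4,4',7,7'-tetramethoxy-5,5'-dimethyl-6,8'-bichromene-2,2'-dione (target, racemic)
Conditions: Me2SO4 (4 equiv), K2CO3, acetone, reflux
Reagents that add atoms: dimethyl sulfate, COS(=O)(=O)OC
Why: O-Alkylation of the vinylogous carboxylates with the hard electrophile dimethyl sulfate under K2CO3 in acetone is the usual conversion of 4-hydroxycoumarins into 4-methoxycoumarins and should favour the C4 oxygen over C3 and over the lactone carbonyl oxygen.

Compound list
1 | 3,5-dimethoxytoluene | COc1cc(C)cc(OC)c1 | starting material
2 | 2-bromo-3,5-dimethoxytoluene | COc1cc(C)c(Br)c(OC)c1 | intermediate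
3 | (2,6-dimethoxy-4-methylphenyl)lithium | [Li]c1c(OC)cc(C)cc1OC | intermediate
4 | (2,6-dimethoxy-4-methylphenyl)zinc chloride | Cl[Zn]c1c(OC)cc(C)cc1OC | intermediate
5 | 2',4,6,6'-tetramethoxy-2,4'-dimethylbiphenyl | COc1cc(C)c(-c2c(OC)cc(C)cc2OC)c(OC)c1 | intermediate
6 | acetyl chloride | CC(Cl)=O | starting material
7 | 3,5'-diacetyl-2',4,6,6'-tetramethoxy-2,4'-dimethylbiphenyl (racemic axis) | COc1cc(OC)c(-c2c(OC)cc(C)c(C(C)=O)c2OC)c(C)c1C(C)=O | intermediate
8 | 3,5'-diacetyl-4,6'-dihydroxy-2',6-dimethoxy-2,4'-dimethylbiphenyl (racemic axis) | CC(=O)c1c(O)cc(OC)c(-c2c(OC)cc(C)c(C(C)=O)c2O)c1C | intermediate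
9 | diethylcarbamoyl chloride | CCN(CC)C(Cl)=O | starting material
10 | 3,5'-diacetyl-2',6-dimethoxy-2,4'-dimethylbiphenyl-4,6'-diyl bis(diethylcarbamate) (racemic axis) | CCN(CC)C(=O)Oc1cc(OC)c(-c2c(OC)cc(C)c(C(C)=O)c2OC(=O)N(CC)CC)c(C)c1C(C)=O | intermediate
11 | 3,3'-(4,6'-dihydroxy-2',6-dimethoxy-2,4'-dimethylbiphenyl-3,5'-diyl)bis(N,N-diethyl-3-oxopropanamide) (racemic axis) | CCN(CC)C(=O)CC(=O)c1c(O)cc(OC)c(-c2c(OC)cc(C)c(C(=O)CC(=O)N(CC)CC)c2O)c1C | intermediate
12 | 4,4'-dihydroxy-7,7'-dimethoxy-5,5'-dimethyl-6,8'-bichromene-2,2'-dione (racemic axis) | COc1cc2oc(=O)cc(O)c2c(C)c1-c1c(OC)cc(C)c2c(O)cc(=O)oc12 | intermediate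
13 | 4,4',7,7'-tetramethoxy-5,5'-dimethyl-6,8'-bichromene-2,2'-dione (racemic axis) | COc1cc2oc(=O)cc(OC)c2c(C)c1-c1c(OC)cc(C)c2c(OC)cc(=O)oc12 | target

Total step count: 8. Longest linear sequence: 8 steps (1 → 2 → 5 → 7 → 8 → 10 → 11 → 12 → 13).

Steps most likely to fail

1. Step 6 (key step).
- What may go wrong: the ring B carbamate is squeezed between the biaryl axis and the acetyl group, so its transfer may stall after ring A has reacted. Hydrolytic loss of a carbamoyl group or intermolecular aldol condensation may compete on prolonged heating.
- Fallback: set out from bis(phenol) 8 and leave out the carbamates. Heating 8 with excess NaH in diethyl carbonate should C-ethoxycarbonylate both ketone enolates (crossed Claisen condensation) to the bis(β-keto ethyl ester) F1. This should lactonise in the same flask onto the neighbouring phenoxides and, after acidification, come back to the route at bis(4-hydroxycoumarin) 12.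

2. Step 2.
- What may go wrong: with four ortho substituents around the new bond, transmetalation and reductive elimination may become slower than hydrodebromination of the bromide and homocoupling of the zinc reagent.
- Fallback: swap the polarity and the coupling type. Bromide 2 is taken by bromine–lithium exchange (n-BuLi, THF, −78 °C), B(OiPr)3 and acidic work-up to (2,4-dimethoxy-6-methylphenyl)boronic acid F2. It carries only one ortho oxygen and is less prone to protodeboronation. Aryllithium 3, made from 1 as in step 2, is quenched with iodine to 2-iodo-1,3-dimethoxy-5-methylbenzene F3. Suzuki–Miyaura coupling of the two (Pd(OAc)2, SPhos, K3PO4, toluene/H2O, 100 °C) returns to biaryl 5.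

3. Step 3.
- What may go wrong: erosion of site selectivity in ring A (attack between the two methoxy groups), a second acylation of an already acylated ring, and partial Lewis acid cleavage of ortho methoxy groups.
- Fallback: set out from biaryl 5 with a twofold Vilsmeier–Haack formylation (POCl3, DMF, 0 to 80 °C). Its bulky, mild chloroiminium electrophile is more position-selective, and the iminium product shuts each ring down after one substitution, so it should give the dialdehyde F4. Addition of MeMgBr (THF, 0 °C) should give the bis(1-hydroxyethyl)biaryl F5 as a mixture of diastereomers. Oxidation with Dess–Martin periodinane (CH2Cl2, rt) erases those centres and rejoins the route at diketone 7.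

Further compounds
F1 | step 6 | diethyl 3,3'-(4,6'-dihydroxy-2',6-dimethoxy-2,4'-dimethylbiphenyl-3,5'-diyl)bis(3-oxopropanoate) | CCOC(=O)CC(=O)c1c(O)cc(OC)c(-c2c(OC)cc(C)c(C(=O)CC(=O)OCC)c2O)c1C
F2 | step 2 | (2,4-dimethoxy-6-methylphenyl)boronic acid | COc1cc(C)c(B(O)O)c(OC)c1
F3 | step 2 | 2-iodo-1,3-dimethoxy-5-methylbenzene | COc1cc(C)cc(OC)c1I
F4 | step 3 | 2',4,6,6'-tetramethoxy-2,4'-dimethylbiphenyl-3,5'-dicarbaldehyde | COc1cc(OC)c(-c2c(OC)cc(C)c(C=O)c2OC)c(C)c1C=O
F5 | step 3 | 1,1'-(2',4,6,6'-tetramethoxy-2,4'-dimethylbiphenyl-3,5'-diyl)diethanol (mixture of diastereomers) | COc1cc(OC)c(-c2c(OC)cc(C)c(C(C)O)c2OC)c(C)c1C(C)O
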